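**Retrosynthetic overview**
1. Germacrane locants are used: C1 CHOH, C2 CH2, C3 C=O, C4/C5 epoxide, C6 lactone O–CH, C7, C8 CH–O‑tigloyl, C9, C10 CH–CH3, C11–C13 α‑methylene lactone. The ten‑membered carbocycle is cut at its β‑hydroxy ketone C1(OH)–C2H2–C3(=O). A retro‑aldol cut of C1–C2 gives an unprotected monocyclic keto aldehyde, so the ring closure is the last step and delivers the natural product itself.
2. Enabling feature: the C3 ketone lies between the CH3 that becomes C2 and the fully substituted epoxide carbon C4. It therefore has one enolisable side only and offers a ketone‑O/epoxide‑O chelate. The cis‑4,5‑epoxide and the trans‑fused γ‑lactone ring (O–C6–C7–C11–C12) hold C3–C8 as a U‑turn, so a dizinc template can grip both chain ends.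
3. The keto aldehyde comes from a bis‑silyl ether by desilylation and a double oxidation that also erases a sacrificial C3 carbinol centre. The C8 tiglate enters with Mitsunobu inversion. The C7–C8 bond, the stereocentres C7 and C8, and the exocyclic methylene arise in one zinc Barbier union of a bromomethyl butenolide with a C8–C1 aldehyde whose C10 comes from the chiral pool.
4. The butenolide comes from (S)‑but‑3‑yn‑2‑ol, acrolein and 2‑(bromomethyl)acrylic acid. The sequence is asymmetric alkynylation (C6), syn‑carbomagnesiation (4Z alkene), hydroxyl‑directed epoxidation (C4, C5), esterification and ring‑closing metathesis.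
5. Ring order: epoxide (step 4), five‑membered lactone (step 6, turned into the α‑methylene‑γ‑lactone in step 10), ten‑membered carbocycle (step 14).

Key step: step 14

Assumption: the sense of induction of the zinc–ProPhenol complexes is assigned by analogy with simple aldehydes. The ligand antipode is defined by the aldehyde face that must be attacked (Re in steps 2 and 14) and is taken to be (R,R) in step 2 and (S,S) in step 14.

Step 1
Reactants: 1 (S)-but-3-yn-2-ol
Product: 2 (S)-tert-butyl(but-3-yn-2-yloxy)dimethylsilane
Conditions: TBSCl, imidazole, CH2Cl2, 0 °C to rt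
Reagents that add atoms: tert-butyldimethylsilyl chloride, CC(C)(C)[Si](C)(C)Cl
Why: Routine silyl ether formation masks the future C3 oxygen, and the chiral-pool carbinol centre (C3, S) is untouched and kept as a sacrificial control element.

Step 2
Reactants: 2 (S)-tert-butyl(but-3-yn-2-yloxy)dimethylsilane; 3 acrolein
Product: 4 (3S,6S)-6-(tert-butyldimethylsilyloxy)hept-1-en-4-yn-3-ol
Conditions: (R,R)-ProPhenol (20 mol %), Me2Zn (3 equiv), Ph3P=O (40 mol %), toluene, 0 °C, slow addition of 3
Reagents that add atoms: none
Why: In this dinuclear-zinc (ProPhenol) catalysed asymmetric alkynylation of an α,β-unsaturated aldehyde, the ligand should deliver the zinc acetylide to the Re face of acrolein and so set the C6 carbinol centre as S.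

Step 3
Reactants: 4 (3S,6S)-6-(tert-butyldimethylsilyloxy)hept-1-en-4-yn-3-ol
Product: 5 (3S,4Z,6S)-6-(tert-butyldimethylsilyloxy)-5-methylhepta-1,4-dien-3-ol
Conditions: MeMgBr (5 equiv), Fe(acac)3 (15 mol %), THF, −78 to 0 °C; aq NH4Cl
Reagents that add atoms: methylmagnesium bromide, C[Mg]Br
Why: In this alkoxide-directed iron-catalysed syn-carbomagnesiation of a propargylic alcohol, methyl goes to the distal alkyne carbon (C4) and the alkenyl–Mg bond at C5 is protonated on work-up, so C3 and C6 end up cis (4Z) and no stereocentre is touched.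

Step 4
Reactants: 5 (3S,4Z,6S)-6-(tert-butyldimethylsilyloxy)-5-methylhepta-1,4-dien-3-ol
Product: 6 (1S)-1-[(2R,3R)-3-[(1S)-1-(tert-butyldimethylsilyloxy)ethyl]-3-methyloxiran-2-yl]prop-2-en-1-ol
Conditions: mCPBA (1.05 equiv), CH2Cl2, −10 °C
Reagents that add atoms: 3-chloroperbenzoic acid, O=C(OO)c1cccc(Cl)c1
Why: In this hydroxyl-directed (Henbest-type) epoxidation, A(1,3) strain in the Z-allylic alcohol holds H6 in the alkene plane, the peracid hydrogen-bonded to C6-OH attacks the face that is also anti to the C3 silyloxy group (matched), which should set 4R,5R as a cis-epoxide, and the monosubstituted vinyl group reacts far more slowly.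

Step 5
Reactants: 6 (1S)-1-[(2R,3R)-3-[(1S)-1-(tert-butyldimethylsilyloxy)ethyl]-3-methyloxiran-2-yl]prop-2-en-1-ol; 7 2-(bromomethyl)acrylic acid
Product: 8 (1S)-1-[(2R,3R)-3-[(1S)-1-(tert-butyldimethylsilyloxy)ethyl]-3-methyloxiran-2-yl]prop-2-en-1-yl 2-(bromomethyl)acrylate
Conditions: DCC, DMAP (5 mol %), CH2Cl2, 0 °C
Reagents that add atoms: none
Why: Steglich esterification acylates C6-OH with retention and brings in C11, C12 and C13, and the low DMAP loading and temperature protect the allylic bromide.

Step 6
Reactants: 8 (1S)-1-[(2R,3R)-3-[(1S)-1-(tert-butyldimethylsilyloxy)ethyl]-3-methyloxiran-2-yl]prop-2-en-1-yl 2-(bromomethyl)acrylate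
Product: 9 (5S)-3-(bromomethyl)-5-[(2R,3R)-3-[(1S)-1-(tert-butyldimethylsilyloxy)ethyl]-3-methyloxiran-2-yl]furan-2(5H)-one
Conditions: Grubbs II (5 mol %), CH2Cl2 (5 mM), reflux
Reagents that add atoms: none
Why: Ring-closing metathesis of the acrylate-type diene closes the five-membered butenolide (C7=C11) with loss of ethene, touches no stereocentre, and tolerates the epoxide, silyl ether and allylic bromide.

Step 7
Reactants: 10 (S)-4-methoxy-2-methyl-4-oxobutanoic acid
Product: 11 methyl (S)-4-hydroxy-3-methylbutanoate
Conditions: BH3·SMe2 (1.1 equiv), THF, −10 to 0 °C; aq work-up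
Reagents that add atoms: none
Why: Chemoselective borane reduction converts the carboxylic acid (future C1) beside the methyl ester (future C8), and the chiral-pool centre C10 is not enolised under these conditions.

Step 8
Reactants: 11 methyl (S)-4-hydroxy-3-methylbutanoate
Product: 12 methyl (S)-4-(tert-butyldimethylsilyloxy)-3-methylbutanoate
Conditions: TBSCl, imidazole, CH2Cl2, 0 °C
Reagents that add atoms: tert-butyldimethylsilyl chloride, CC(C)(C)[Si](C)(C)Cl
Why: Immediate silyl ether formation blocks lactonisation of the γ-hydroxy ester and protects C1-OH without touching C10.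

Step 9
Reactants: 12 methyl (S)-4-(tert-butyldimethylsilyloxy)-3-methylbutanoate
Product: 13 (S)-4-(tert-butyldimethylsilyloxy)-3-methylbutanal
Conditions: DIBAL-H (1.05 equiv), CH2Cl2, −78 °C; Rochelle salt
Reagents that add atoms: none
Why: Low-temperature DIBAL-H half-reduction of the ester stops at the tetrahedral aluminate and gives the C8 aldehyde on work-up, and C10 is β to the carbonyl and cannot epimerise.

Step 10
Reactants: 9 (5S)-3-(bromomethyl)-5-[(2R,3R)-3-[(1S)-1-(tert-butyldimethylsilyloxy)ethyl]-3-methyloxiran-2-yl]furan-2(5H)-one; 13 (S)-4-(tert-butyldimethylsilyloxy)-3-methylbutanal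
Product: 14 (4R,5S)-4-[(1S,3S)-4-(tert-butyldimethylsilyloxy)-1-hydroxy-3-methylbutyl]-5-[(2R,3R)-3-[(1S)-1-(tert-butyldimethylsilyloxy)ethyl]-3-methyloxiran-2-yl]-3-methylenedihydrofuran-2(3H)-one
Conditions: Zn dust, THF/sat. aq NH4Cl (2:1), 0 °C to rt
Reagents that add atoms: none
Why: Zinc Barbier allylation (SE2′, γ-attack) with a 3-(bromomethyl)butenolide forms C7–C8 and shifts the double bond to the exocyclic C11=C13 position; the aldehyde should approach C7 anti to the C6 oxiranyl group (7R, trans-lactone) and, through a Zimmerman–Traxler chair with the ring-locked E-type allylzinc, give the anti adduct (8S), which is the C8 epimer that the next step needs.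

Step 11
Reactants: 14 (4R,5S)-4-[(1S,3S)-4-(tert-butyldimethylsilyloxy)-1-hydroxy-3-methylbutyl]-5-[(2R,3R)-3-[(1S)-1-(tert-butyldimethylsilyloxy)ethyl]-3-methyloxiran-2-yl]-3-methylenedihydrofuran-2(3H)-one; 15 tiglic acid ((E)-2-methylbut-2-enoic acid)
Product: 16 bis-TBS seco-tiglate: compound 14 with C8 inverted to R and carrying the (E)-2-methylbut-2-enoate, all other centres as in 14
Conditions: PPh3, DIAD, toluene, 0 °C to rt
Reagents that add atoms: none
Why: In this Mitsunobu esterification, SN2 displacement of the C8 oxyphosphonium ion by tiglate installs the ester and inverts C8 from S to R in one operation, with the E geometry of the acid retained.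

Step 12
Reactants: 16 bis-TBS seco-tiglate
Product: 17 seco-diol: compound 16 with both silyl groups replaced by H (free primary C1-OH and secondary C3-OH), all centres unchanged
Conditions: HF·pyridine, pyridine, THF, 0 °C to rt
Reagents that add atoms: none
Why: Fluoride-mediated cleavage removes both silyl ethers under buffered, weakly acidic conditions that should spare the epoxide, tiglate and α-methylene lactone, and no stereocentre changes.

Step 13
Reactants: 17 seco-diol
Product: 18 seco keto aldehyde: (6S,7R)-α-methylene-γ-butyrolactone bearing at C6 the (4R,5R)-cis-epoxide with an acetyl group on C4 and at C7 the (8R)-tigloyloxy-(10S)-methyl-4-oxobutyl chain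
Conditions: DMP (3 equiv), NaHCO3, CH2Cl2, 0 °C to rt
Reagents that add atoms: none
Why: A double Dess–Martin oxidation turns C1-OH into the aldehyde and C3-OH into the methyl ketone in one operation and erases the sacrificial C3 centre, and the buffered non-basic medium should leave C10 intact.

Step 14
Reactants: 18 seco keto aldehyde
Product: 19 target
Conditions: (S,S)-ProPhenol (1.1 equiv), Et2Zn (2.2 equiv), t-BuOH (1.1 equiv), THF, rt; then 18 by syringe pump (final 1 mM), 4 Å MS, −20 °C; pH 7 buffer
Reagents that add atoms: none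
Why: Proposed new method: ProPhenol, two Et2Zn and t-BuOH assemble a dizinc complex with one basic Zn–Ot-Bu site; the C3 ketone of 18 docks on it through its carbonyl and epoxide oxygens (five-membered chelate) and is deprotonated at C2, the C1 aldehyde binds to the neighbouring zinc, and the bridging zinc enolate adds to it, so the two chain ends are tied by a temporary dizinc tether and the product is held as a six-membered zinc aldolate chelate until the quench. The closest known reaction type is the intermolecular direct aldol addition of methyl ketones and of chelating α-oxygenated ketones to α-branched aldehydes under dinuclear zinc–ProPhenol catalysis; what is new is the intramolecular medium-ring setting and the use of a full equivalent of the complex as template and thermodynamic sink. The ten-membered carbocycle closes in a 10-(enolendo)-exo-trig mode, and the cis-epoxide (C3 and C6 on the same side) together with the trans-fused γ-lactone (O–C6–C7–C11–C12) already fixes the C3–C8 segment as a U-turn that points C2 and C1 at each other. The one new stereocentre, C1, is controlled by the ligand, whose diarylcarbinol pocket should leave only the Re face of the zinc-bound aldehyde open (1R), while C4–C8 and C10 are spectators. The step needs enolisation of the ketone and not of the aldehyde, and 1,2-addition to C1 and not Michael addition to C13: C4 is fully substituted, so C2 is the only enolisable position of the ketone, bidentate binding acidifies only this carbonyl whereas the monodentate aldehyde offers only a hindered tertiary C10–H, and attack on the α-methylene lactone would demand a strained eight-membered closure onto a weaker electrophile. Slow addition to 1 mM should suppress dimers, and the low temperature and chelation should stop retro-aldol cleavage and loss of water to the C1=C2 enone.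

**Compound list**
1 | (S)-but-3-yn-2-ol | C#C[C@H](C)O | starting material
2 | (S)-tert-butyl(but-3-yn-2-yloxy)dimethylsilane | C#C[C@H](C)O[Si](C)(C)C(C)(C)C | intermediate
3 | acrolein | C=CC=O | starting material
4 | (3S,6S)-6-(tert-butyldimethylsilyloxy)hept-1-en-4-yn-3-ol | C=C[C@H](O)C#C[C@H](C)O[Si](C)(C)C(C)(C)C | intermediate
5 | (3S,4Z,6S)-6-(tert-butyldimethylsilyloxy)-5-methylhepta-1,4-dien-3-ol | C=C[C@H](O)/C=C(/C)[C@H](C)O[Si](C)(C)C(C)(C)C | intermediate
6 | (1S)-1-[(2R,3R)-3-[(1S)-1-(tert-butyldimethylsilyloxy)ethyl]-3-methyloxiran-2-yl]prop-2-en-1-ol | C=C[C@H](O)[C@H]1O[C@@]1(C)[C@H](C)O[Si](C)(C)C(C)(C)C | intermediate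
7 | 2-(bromomethyl)acrylic acid | C=C(CBr)C(=O)O | starting material
8 | 2-(bromomethyl)acrylate ester of 6 | C=C[C@H](OC(=O)C(=C)CBr)[C@H]1O[C@@]1(C)[C@H](C)O[Si](C)(C)C(C)(C)C | intermediate
9 | (5S)-3-(bromomethyl)-5-[(2R,3R)-3-[(1S)-1-(tert-butyldimethylsilyloxy)ethyl]-3-methyloxiran-2-yl]furan-2(5H)-one | O=C1O[C@@H](C=C1CBr)[C@H]1O[C@@]1(C)[C@H](C)O[Si](C)(C)C(C)(C)C | intermediate
10 | (S)-4-methoxy-2-methyl-4-oxobutanoic acid | COC(=O)C[C@H](C)C(=O)O | starting material
11 | methyl (S)-4-hydroxy-3-methylbutanoate | COC(=O)C[C@H](C)CO | intermediate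
12 | methyl (S)-4-(tert-butyldimethylsilyloxy)-3-methylbutanoate | COC(=O)C[C@H](C)CO[Si](C)(C)C(C)(C)C | intermediate
13 | (S)-4-(tert-butyldimethylsilyloxy)-3-methylbutanal | O=CC[C@H](C)CO[Si](C)(C)C(C)(C)C | intermediate
14 | Barbier adduct, (8S)-alcohol | C=C1C(=O)O[C@H]([C@H]2O[C@@]2(C)[C@H](C)O[Si](C)(C)C(C)(C)C)[C@H]1[C@@H](O)C[C@H](C)CO[Si](C)(C)C(C)(C)C | intermediate
15 | tiglic acid | C/C=C(\C)C(=O)O | starting material
16 | bis-TBS seco-tiglate, (8R) | C=C1C(=O)O[C@H]([C@H]2O[C@@]2(C)[C@H](C)O[Si](C)(C)C(C)(C)C)[C@H]1[C@H](OC(=O)/C(C)=C/C)C[C@H](C)CO[Si](C)(C)C(C)(C)C | intermediate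
17 | seco-diol | C=C1C(=O)O[C@H]([C@H]2O[C@@]2(C)[C@H](C)O)[C@H]1[C@H](OC(=O)/C(C)=C/C)C[C@H](C)CO | intermediate
18 | seco keto aldehyde | C=C1C(=O)O[C@H]([C@H]2O[C@@]2(C)C(C)=O)[C@H]1[C@H](OC(=O)/C(C)=C/C)C[C@H](C)C=O | intermediate
19 | target | C=C1C(=O)O[C@H]2[C@H]1[C@H](OC(=O)/C(C)=C/C)C[C@H](C)[C@H](O)CC(=O)[C@]1(C)O[C@H]21 | target

**Step count**
- Total step count: 14.
- Longest linear sequence: 11 steps (steps 1–6 and 10–14, from 1).

**Steps most likely to fail**

Step 14 (labelled step).
- What may go wrong: competing enolisation and epimerisation of the aldehyde at C10, oligomerisation in place of ring closure, or an aldol equilibrium that lies on the open-chain side.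
- The fallback sets out from 17 and comes back at 19. It generates the C2 enolate reductively from a halide instead of by deprotonation.
- Selective silylation of the primary hydroxyl of 17 (TESCl, imidazole, −20 °C) would give the mono-TES ether F1, and Dess–Martin oxidation the epoxy methyl ketone F2.
- Soft enolisation (TMSOTf, Et3N, −78 °C) would give the trimethylsilyl enol ether F3, and NBS the bromomethyl ketone F4.
- HF·pyridine would free the primary alcohol F5, and Dess–Martin oxidation would give the bromo keto aldehyde F6.
- Dropwise addition of SmI2 (2.0 equiv) to F6 in THF at −78 °C under high dilution closes the same bond and gives 19. This samarium Reformatsky-type aldol is the known way to close medium carbocycles from α-bromo ketone aldehydes.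
- Inverse addition of the reductant protects the epoxy ketone and the α-methylene lactone from over-reduction.

Step 11.
- What may go wrong: slow SN2 displacement at the hindered C8 oxyphosphonium ion, so that elimination or conjugate addition of the phosphine to the α-methylene lactone takes over.
- The fallback sets out from 14 and comes back at 16. It replaces substitution by a redox inversion.
- Dess–Martin oxidation of 14 would give the C8 ketone F7.
- Corey–Bakshi–Shibata reduction ((S)-Me-CBS, catecholborane, −78 °C, reagent control) would give the (8R)-alcohol F8.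
- Yamaguchi esterification of F8 with 15 (2,4,6-trichlorobenzoyl chloride, Et3N, DMAP) would give 16 with retention.

Step 3.
- What may go wrong: loss of regiocontrol or incomplete syn-addition on an alkyne flanked by two oxygenated carbons, or decomposition of the allylic alkoxide under the iron/Grignard conditions.
- The fallback sets out from 1 and comes back at 5, bypassing steps 1–3. It builds the Z-alkene before C6.
- Copper-mediated anti-carbomagnesiation of 1 (MeMgBr, CuI, then I2) would give (S,Z)-4-iodo-3-methylbut-3-en-2-ol F9, and silylation its TBS ether F10.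
- Iodine–lithium exchange (t-BuLi, −78 °C) and acylation with N-methoxy-N-methylacrylamide would give the cross-conjugated Z-dienone F11.
- Corey–Bakshi–Shibata reduction ((R)-Me-CBS, catecholborane) would set C6 and give 5.

**Further compounds**
F1 | step 14 | mono-TES ether of 17 (C1-O-TES, C3-OH free) | C=C1C(=O)O[C@H]([C@H]2O[C@@]2(C)[C@H](C)O)[C@H]1[C@H](OC(=O)/C(C)=C/C)C[C@H](C)CO[Si](CC)(CC)CC
F2 | step 14 | epoxy methyl ketone, C1-O-TES | C=C1C(=O)O[C@H]([C@H]2O[C@@]2(C)C(C)=O)[C@H]1[C@H](OC(=O)/C(C)=C/C)C[C@H](C)CO[Si](CC)(CC)CC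
F3 | step 14 | trimethylsilyl enol ether of F2 | C=C1C(=O)O[C@H]([C@H]2O[C@@]2(C)C(=C)O[Si](C)(C)C)[C@H]1[C@H](OC(=O)/C(C)=C/C)C[C@H](C)CO[Si](CC)(CC)CC
F4 | step 14 | bromomethyl ketone, C1-O-TES | C=C1C(=O)O[C@H]([C@H]2O[C@@]2(C)C(=O)CBr)[C@H]1[C@H](OC(=O)/C(C)=C/C)C[C@H](C)CO[Si](CC)(CC)CC
F5 | step 14 | bromomethyl ketone, free C1-OH | C=C1C(=O)O[C@H]([C@H]2O[C@@]2(C)C(=O)CBr)[C@H]1[C@H](OC(=O)/C(C)=C/C)C[C@H](C)CO
F6 | step 14 | bromo keto aldehyde | C=C1C(=O)O[C@H]([C@H]2O[C@@]2(C)C(=O)CBr)[C@H]1[C@H](OC(=O)/C(C)=C/C)C[C@H](C)C=O
F7 | step 11 | C8 ketone from 14 | C=C1C(=O)O[C@H]([C@H]2O[C@@]2(C)[C@H](C)O[Si](C)(C)C(C)(C)C)[C@H]1C(=O)C[C@H](C)CO[Si](C)(C)C(C)(C)C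
F8 | step 11 | (8R)-alcohol, C8 epimer of 14 | C=C1C(=O)O[C@H]([C@H]2O[C@@]2(C)[C@H](C)O[Si](C)(C)C(C)(C)C)[C@H]1[C@H](O)C[C@H](C)CO[Si](C)(C)C(C)(C)C
F9 | step 3 | (S,Z)-4-iodo-3-methylbut-3-en-2-ol | I/C=C(/C)[C@H](C)O
F10 | step 3 | TBS ether of F9 | I/C=C(/C)[C@H](C)O[Si](C)(C)C(C)(C)C
F11 | step 3 | (S,Z)-6-(tert-butyldimethylsilyloxy)-5-methylhepta-1,4-dien-3-one | C=CC(=O)/C=C(/C)[C@H](C)O[Si](C)(C)C(C)(C)C
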